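**Plan**
- Retrosynthesis: cut first the C4–O–C4 ether between the middle and lower flavan units, then the C4–C8 bond between the upper and middle units. Inside the middle unit, cut the C4–C4a bond of the pyran ring, which leads back to a 3-methylidene-2,3-dihydrobenzofuran whose exocyclic CH2 is the future C4.
- Enabling feature: in the middle unit, C4a of ring A lies ortho to C5–O and C8a–O1 and para to C7–O, so it is a phloroglucinol-type carbon of very high migratory aptitude. C3 bears oxygen and C4 is the carbon next to ring A. A 1,2-shift of that aryl carbon from C3 to the exocyclic carbon, set off by PhI(OH)OTs, therefore enlarges the furan ring to the pyran-3-one.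
- Forward order: allene heteroannulation (benzofuran ring), ring expansion to the flavan-3-one, reduction, C4 thioether, BF3 coupling with the 8-bromo upper-unit electrophile, silver-mediated etherification with the lower-unit 4-ol, hydrogenolysis.
- Stereochemistry: upper and lower units come from (−)- and (+)-epicatechin. C2/C3 of the middle unit are set by dynamic kinetic resolution in the transfer hydrogenation of the C2-labile ketone. C4 of the upper and middle units is set by β attack on the C4 cations, trans to the 3-oxygen. C4 of the lower unit is set by DDQ hydroxylation, oxidation and hydride reduction anti to 3-OBn.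

Key step: step 4

Remark: (+)-epicatechin (2S,3S), the enantiomer of the common natural compound, is taken as a purchasable starting material; it also forms from (+)-catechin by epimerisation at C2.

**Route**

Step 1
Reactants: 1 3,5-bis(benzyloxy)phenol
Product: 2 3,5-bis(benzyloxy)-2-iodophenol
Conditions: BnMe3N·ICl2 (1.0 equiv), NaHCO3, CH2Cl2–MeOH, rt
Reagents that add atoms: benzyltrimethylammonium dichloroiodate, C[N+](C)(C)Cc1ccccc1.Cl[I-]Cl
Why: Electrophilic aromatic iodination ortho to the free phenol (between OH and OBn), as this reagent does with 3,5-dimethoxyphenol; one equivalent limits di-iodination.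

Step 2
Reactants: 3 4-bromo-1,2-bis(benzyloxy)benzene
Product: 4 1,2-bis(benzyloxy)-4-(propa-1,2-dien-1-yl)benzene
Conditions: CH2=C=CHSnBu3, Pd(PPh3)4 (5 mol %), LiCl, DMF, 90 °C
Reagents that add atoms: tributyl(propa-1,2-dien-1-yl)stannane, CCCC[Sn](CCCC)(CCCC)C=C=C
Why: Stille cross-coupling of an allenylstannane should give the arylallene by reductive elimination from the aryl(allenyl)palladium intermediate.

Step 3
Reactants: 2 3,5-bis(benzyloxy)-2-iodophenol; 4 1,2-bis(benzyloxy)-4-(propa-1,2-dien-1-yl)benzene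
Product: 5 racemic 4,6-bis(benzyloxy)-2-[3,4-bis(benzyloxy)phenyl]-3-methylidene-2,3-dihydro-1-benzofuran
Conditions: Pd(OAc)2 (5 mol %), PPh3, K2CO3, n-Bu4NCl, DMF, 80 °C
Reagents that add atoms: none
Why: Larock heteroannulation of a 1,2-diene: the arylpalladium iodide adds its aryl carbon to the central allene carbon and the phenoxide closes 5-exo on the aryl-bearing terminus of the allylpalladium, giving the 2-aryl-3-methylidene ring; C2 forms racemic, which is harmless because it is equilibrated in step 5.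

Step 4
Reactants: 5 racemic 4,6-bis(benzyloxy)-2-[3,4-bis(benzyloxy)phenyl]-3-methylidene-2,3-dihydro-1-benzofuran
Product: 7 racemic 5,7-bis(benzyloxy)-2-[3,4-bis(benzyloxy)phenyl]chroman-3-one, via methoxy iodane adduct 6 (not isolated)
Conditions: PhI(OH)OTs (1.1 equiv), MeOH–H2O 95:5, 0 °C, 15 min
Reagents that add atoms: water, O
Why: The electrophilic trivalent iodine of PhI(OH)OTs adds to the CH2 end of the exocyclic alkene and methanol caps the C3 cation, which is benzylic to ring A, giving 6; the ring-A carbon C3a then shifts from C3 to the CH2 carbon with loss of iodobenzene, and hydrolysis of the resulting C3 oxocarbenium gives the ketone. The closest known reaction is the PhI(OH)OTs-mediated oxidative ring expansion of 1-methylidene benzocycloalkanes to the homologous β-aryl ketones, a semipinacol-type Wagner–Meerwein shift. No ring is closed by cyclisation: the pyran ring arises from the furan ring by this 1,2-aryl shift, which inserts the former exocyclic carbon (new C4) between C3 and C4a. No stereocentre is set; C2 is carried over and becomes α to the ketone, where it is left free to equilibrate for step 5. The step needs migration of the aryl carbon and not of C2, and it must outrun loss of H-2 to the aromatic benzofuran; the migrating carbon is ortho, ortho and para to three ether oxygens and bridges readily, C2 is deactivated by O1, and methanol at 0 °C should intercept the C3 cation before it eliminates.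

Step 5
Reactants: 7 racemic 5,7-bis(benzyloxy)-2-[3,4-bis(benzyloxy)phenyl]chroman-3-one
Product: 8 (2R,3R)-5,7-bis(benzyloxy)-2-[3,4-bis(benzyloxy)phenyl]chroman-3-ol (2,3-cis; 5,7,3',4'-tetra-O-benzyl-(−)-epicatechin)
Conditions: RuCl[(R,R)-TsDPEN](p-cymene) (2 mol %), HCO2H–Et3N 5:2, EtOAc, 35 °C
Reagents that add atoms: none
Why: Noyori transfer hydrogenation under dynamic kinetic resolution: H-2 is α to the ketone, benzylic and α to oxygen, so the two ketone enantiomers should interconvert through the enol faster than they are reduced, and the catalyst should reduce the (2R) ketone from the face opposite the 2-aryl group to the cis (2R,3R) alcohol, as in the cis-selective reduction of 2-aryl cycloalkanones; the (R,R) ligand is assigned by analogy with aryl ketones, the C2 side taking the place of the aryl group.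

Step 6
Reactants: 8 (2R,3R)-5,7-bis(benzyloxy)-2-[3,4-bis(benzyloxy)phenyl]chroman-3-ol
Product: 9 (2R,3R,4S)-5,7-bis(benzyloxy)-2-[3,4-bis(benzyloxy)phenyl]-4-(2-ethoxyethoxy)chroman-3-ol (4β; 3,4-trans)
Conditions: DDQ (2 equiv), HOCH2CH2OEt (10 equiv), CH2Cl2, rt
Reagents that add atoms: 2-ethoxyethanol, CCOCCO
Why: DDQ abstracts hydride from C4, which is activated by the ortho and para ether oxygens of ring A, and the alcohol adds to the cation trans to the axial 3-OH (β face), the established benzylic oxidation of benzylated epicatechin.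

Step 7
Reactants: 9 (2R,3R,4S)-5,7-bis(benzyloxy)-2-[3,4-bis(benzyloxy)phenyl]-4-(2-ethoxyethoxy)chroman-3-ol
Product: 10 (2R,3S,4S)-5,7-bis(benzyloxy)-2-[3,4-bis(benzyloxy)phenyl]-4-[(2,6-dimethylphenyl)sulfanyl]chroman-3-ol (4β; 3,4-trans)
Conditions: 2,6-Me2C6H3SH (3 equiv), BF3·OEt2, CH2Cl2, −78 → −30 °C
Reagents that add atoms: 2,6-dimethylbenzenethiol, Cc1cccc(C)c1S
Why: Lewis-acid ionisation of the 4-alkoxy group and capture by the thiol on the β face (thiolysis-type exchange); excess thiol outcompetes self-condensation through C8, and the hindered aryl thioether is inert to hard Lewis acids, so it is carried as a latent, silver-activatable leaving group.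

Step 8
Reactants: 11 (−)-epicatechin, (2R,3R)-2-(3,4-dihydroxyphenyl)chromane-3,5,7-triol
Product: 12 (2R,3R)-3,5,7-tris(benzyloxy)-2-[3,4-bis(benzyloxy)phenyl]chromane (penta-O-benzyl-(−)-epicatechin)
Conditions: NaH (6 equiv), BnBr (6 equiv), DMF, 0 °C → rt
Reagents that add atoms: benzyl bromide, BrCc1ccccc1
Why: Williamson etherification of all five hydroxyl groups; the 3-OH is capped as well so that the upper unit carries no free alcohol in step 16.

Step 9
Reactants: 12 (2R,3R)-3,5,7-tris(benzyloxy)-2-[3,4-bis(benzyloxy)phenyl]chromane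
Product: 13 (2R,3R)-8-bromo-3,5,7-tris(benzyloxy)-2-[3,4-bis(benzyloxy)phenyl]chromane
Conditions: NBS (1.0 equiv), CH2Cl2, −78 °C
Reagents that add atoms: N-bromosuccinimide, O=C1CCC(=O)N1Br
Why: Electrophilic bromination at C8, the most nucleophilic position of ring A; the bromine blocks C8 so that the electrophile of step 10 cannot condense with itself, and it is removed in step 17.

Step 10
Reactants: 13 (2R,3R)-8-bromo-3,5,7-tris(benzyloxy)-2-[3,4-bis(benzyloxy)phenyl]chromane
Product: 14 (2R,3R,4S)-8-bromo-3,5,7-tris(benzyloxy)-2-[3,4-bis(benzyloxy)phenyl]-4-(2-ethoxyethoxy)chromane (4β; 3,4-trans)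
Conditions: DDQ (2 equiv), HOCH2CH2OEt (10 equiv), CH2Cl2, rt
Reagents that add atoms: 2-ethoxyethanol, CCOCCO
Why: Same DDQ benzylic oxidation as step 6; the alcohol enters trans to the 3-OBn.

Step 11
Reactants: 14 (2R,3R,4S)-8-bromo-3,5,7-tris(benzyloxy)-2-[3,4-bis(benzyloxy)phenyl]-4-(2-ethoxyethoxy)chromane; 10 (2R,3S,4S)-5,7-bis(benzyloxy)-2-[3,4-bis(benzyloxy)phenyl]-4-[(2,6-dimethylphenyl)sulfanyl]chroman-3-ol
Product: 15 [8-bromo-3,5,7,3',4'-penta-O-benzyl-epicatechin]-(4β→8)-[4β-(2,6-dimethylphenylsulfanyl)-5,7,3',4'-tetra-O-benzyl-epicatechin]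
Conditions: BF3·OEt2, CH2Cl2, −78 °C (10 in 1.5-fold excess)
Reagents that add atoms: none
Why: Friedel–Crafts interflavan coupling: the hard Lewis acid ionises only the 4-alkoxy group of 14, and C8 of 10 (more nucleophilic and less hindered than C6) attacks the C4 cation on the β face, trans to the 3-OBn, giving the 4β→8 bond of the procyanidin B2 type while the aryl thioether stays intact.

Step 12
Reactants: 16 (+)-epicatechin, (2S,3S)-2-(3,4-dihydroxyphenyl)chromane-3,5,7-triol
Product: 17 (2S,3S)-3,5,7-tris(benzyloxy)-2-[3,4-bis(benzyloxy)phenyl]chromane (penta-O-benzyl-(+)-epicatechin)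
Conditions: NaH (6 equiv), BnBr (6 equiv), DMF, 0 °C → rt
Reagents that add atoms: benzyl bromide, BrCc1ccccc1
Why: Williamson etherification; the 3-O-benzyl group leaves only the 4-hydroxyl made later free to act as nucleophile.

Step 13
Reactants: 17 (2S,3S)-3,5,7-tris(benzyloxy)-2-[3,4-bis(benzyloxy)phenyl]chromane
Product: 18 (2S,3S,4R)-3,5,7-tris(benzyloxy)-2-[3,4-bis(benzyloxy)phenyl]chroman-4-ol (2,3-cis-3,4-trans)
Conditions: DDQ (1.5 equiv), CH2Cl2–H2O, rt
Reagents that add atoms: water, O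
Why: DDQ benzylic oxidation at C4 with water as the nucleophile, which enters trans to the 3-OBn.

Step 14
Reactants: 18 (2S,3S,4R)-3,5,7-tris(benzyloxy)-2-[3,4-bis(benzyloxy)phenyl]chroman-4-ol
Product: 19 (2S,3R)-3,5,7-tris(benzyloxy)-2-[3,4-bis(benzyloxy)phenyl]chroman-4-one (2,3-cis)
Conditions: Dess–Martin periodinane, NaHCO3, CH2Cl2, 0 °C → rt
Reagents that add atoms: none
Why: Dess–Martin oxidation of the benzylic alcohol; the buffered, non-basic medium should avoid epimerisation at C3.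

Step 15
Reactants: 19 (2S,3R)-3,5,7-tris(benzyloxy)-2-[3,4-bis(benzyloxy)phenyl]chroman-4-one
Product: 20 (2S,3S,4S)-3,5,7-tris(benzyloxy)-2-[3,4-bis(benzyloxy)phenyl]chroman-4-ol (all-cis)
Conditions: NaBH4, CeCl3·7H2O, MeOH–THF, −40 °C
Reagents that add atoms: none
Why: Luche-type reduction: hydride should add to the C4 ketone from the face opposite the quasi-axial 3-OBn, giving the 3,4-cis alcohol, so that steps 13–15 amount to a hydroxylation with the configuration opposite to direct DDQ hydroxylation.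

Step 16
Reactants: 15 [8-bromo-3,5,7,3',4'-penta-O-benzyl-epicatechin]-(4β→8)-[4β-(2,6-dimethylphenylsulfanyl)-5,7,3',4'-tetra-O-benzyl-epicatechin]; 20 (2S,3S,4S)-3,5,7-tris(benzyloxy)-2-[3,4-bis(benzyloxy)phenyl]chroman-4-ol
Product: 21 [8-bromo-3,5,7,3',4'-penta-O-benzyl-epicatechin]-(4β→8)-[5,7,3',4'-tetra-O-benzyl-epicatechin]-(4β→O→4)-[(2S,3S,4S)-3,5,7,3',4'-penta-O-benzyl-flavan-3,4-diol]
Conditions: AgBF4, 2,6-di-tert-butyl-4-methylpyridine, 4 Å MS, CH2Cl2, −40 → 0 °C (20 in 3-fold excess)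
Reagents that add atoms: none
Why: The thiophilic silver ion ionises the C4–S bond of the middle unit without protic or hard Lewis acid, and the secondary alcohol of 20, kinetically far more nucleophilic than its free aromatic carbons, should capture the C4 cation on the β face trans to the 3-OH, as in silver-mediated syntheses of ether-linked biflavanoids from 4-sulfanylflavans; the pyridine base removes HBF4 so that the new bis-benzylic ether does not re-ionise.

Step 17
Reactants: 21 [8-bromo-3,5,7,3',4'-penta-O-benzyl-epicatechin]-(4β→8)-[5,7,3',4'-tetra-O-benzyl-epicatechin]-(4β→O→4)-[(2S,3S,4S)-3,5,7,3',4'-penta-O-benzyl-flavan-3,4-diol]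
Product: 22 CNP0310719.1, epicatechin-(4β→8)-epicatechin-(4β→O→4)-[(2S,3S,4S)-2-(3,4-dihydroxyphenyl)chromane-3,4,5,7-tetrol]
Conditions: H2 (1 atm), Pd(OH)2/C, NaHCO3, THF–MeOH–H2O, rt
Reagents that add atoms: none
Why: Hydrogenolysis of the fourteen benzyl ethers and of the aryl bromide; O-benzyl ethers cleave much faster than the hindered secondary C4–O–C4 ether, bicarbonate neutralises the HBr that would cleave that acid-labile ether, and the reaction is stopped as soon as debenzylation is complete.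

**Compound list**

1 | 3,5-bis(benzyloxy)phenol | Oc1cc(OCc2ccccc2)cc(OCc2ccccc2)c1 | starting material
2 | 3,5-bis(benzyloxy)-2-iodophenol | Oc1cc(OCc2ccccc2)cc(OCc2ccccc2)c1I | intermediate
3 | 4-bromo-1,2-bis(benzyloxy)benzene | Brc1ccc(OCc2ccccc2)c(OCc2ccccc2)c1 | starting material
4 | 1,2-bis(benzyloxy)-4-(propa-1,2-dien-1-yl)benzene | C=C=Cc1ccc(OCc2ccccc2)c(OCc2ccccc2)c1 | intermediate
5 | racemic 4,6-bis(benzyloxy)-2-[3,4-bis(benzyloxy)phenyl]-3-methylidene-2,3-dihydro-1-benzofuran | C=C1c2c(OCc3ccccc3)cc(OCc3ccccc3)cc2OC1c1ccc(OCc3ccccc3)c(OCc3ccccc3)c1 | intermediate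
6 | methoxy iodane adduct: racemic 4,6-bis(benzyloxy)-2-[3,4-bis(benzyloxy)phenyl]-3-methoxy-3-{[phenyl(tosyloxy)iodanyl]methyl}-2,3-dihydro-1-benzofuran | COC1(C[I](c2ccccc2)OS(=O)(=O)c2ccc(C)cc2)c2c(OCc3ccccc3)cc(OCc3ccccc3)cc2OC1c1ccc(OCc3ccccc3)c(OCc3ccccc3)c1 | intermediate (not isolated)
7 | racemic 5,7-bis(benzyloxy)-2-[3,4-bis(benzyloxy)phenyl]chroman-3-one (tetra-O-benzyl flavan-3-one) | O=C1Cc2c(OCc3ccccc3)cc(OCc3ccccc3)cc2OC1c1ccc(OCc3ccccc3)c(OCc3ccccc3)c1 | intermediate
8 | (2R,3R)-5,7-bis(benzyloxy)-2-[3,4-bis(benzyloxy)phenyl]chroman-3-ol (2,3-cis; tetra-O-benzyl-(−)-epicatechin) | C(c3ccccc3)Oc1cc(OCc3ccccc3)c2c(c1)O[C@H](c1ccc(OCc3ccccc3)c(OCc3ccccc3)c1)[C@H](O)C2 | intermediate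
9 | (2R,3R,4S)-5,7-bis(benzyloxy)-2-[3,4-bis(benzyloxy)phenyl]-4-(2-ethoxyethoxy)chroman-3-ol (4β) | C(c3ccccc3)Oc1cc(OCc3ccccc3)c2c(c1)O[C@H](c1ccc(OCc3ccccc3)c(OCc3ccccc3)c1)[C@H](O)[C@H]2OCCOCC | intermediate
10 | (2R,3S,4S)-5,7-bis(benzyloxy)-2-[3,4-bis(benzyloxy)phenyl]-4-[(2,6-dimethylphenyl)sulfanyl]chroman-3-ol (4β) | C(c3ccccc3)Oc1cc(OCc3ccccc3)c2c(c1)O[C@H](c1ccc(OCc3ccccc3)c(OCc3ccccc3)c1)[C@H](O)[C@H]2Sc1c(C)cccc1C | intermediate
11 | (−)-epicatechin, (2R,3R)-2-(3,4-dihydroxyphenyl)chromane-3,5,7-triol | Oc1cc(O)c2c(c1)O[C@H](c1ccc(O)c(O)c1)[C@H](O)C2 | starting material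
12 | (2R,3R)-3,5,7-tris(benzyloxy)-2-[3,4-bis(benzyloxy)phenyl]chromane (penta-O-benzyl-(−)-epicatechin) | C(c3ccccc3)Oc1cc(OCc3ccccc3)c2c(c1)O[C@H](c1ccc(OCc3ccccc3)c(OCc3ccccc3)c1)[C@H](OCc1ccccc1)C2 | intermediate
13 | (2R,3R)-8-bromo-3,5,7-tris(benzyloxy)-2-[3,4-bis(benzyloxy)phenyl]chromane | C(c3ccccc3)Oc1cc(OCc3ccccc3)c2c(c1Br)O[C@H](c1ccc(OCc3ccccc3)c(OCc3ccccc3)c1)[C@H](OCc1ccccc1)C2 | intermediate
14 | (2R,3R,4S)-8-bromo-3,5,7-tris(benzyloxy)-2-[3,4-bis(benzyloxy)phenyl]-4-(2-ethoxyethoxy)chromane (4β) | C(c3ccccc3)Oc1cc(OCc3ccccc3)c2c(c1Br)O[C@H](c1ccc(OCc3ccccc3)c(OCc3ccccc3)c1)[C@H](OCc1ccccc1)[C@H]2OCCOCC | intermediate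
15 | [8-bromo-3,5,7,3',4'-penta-O-benzyl-epicatechin]-(4β→8)-[4β-(2,6-dimethylphenylsulfanyl)-5,7,3',4'-tetra-O-benzyl-epicatechin]; both units 2,3-cis-3,4-trans | C(c3ccccc3)Oc1cc(OCc3ccccc3)c2c(c1Br)O[C@H](c1ccc(OCc3ccccc3)c(OCc3ccccc3)c1)[C@H](OCc1ccccc1)[C@H]2c1c(OCc3ccccc3)cc(OCc3ccccc3)c2c1O[C@H](c1ccc(OCc3ccccc3)c(OCc3ccccc3)c1)[C@H](O)[C@H]2Sc1c(C)cccc1C | intermediate
16 | (+)-epicatechin, (2S,3S)-2-(3,4-dihydroxyphenyl)chromane-3,5,7-triol | Oc1cc(O)c2c(c1)O[C@@H](c1ccc(O)c(O)c1)[C@@H](O)C2 | starting material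
17 | (2S,3S)-3,5,7-tris(benzyloxy)-2-[3,4-bis(benzyloxy)phenyl]chromane (penta-O-benzyl-(+)-epicatechin) | C(c3ccccc3)Oc1cc(OCc3ccccc3)c2c(c1)O[C@@H](c1ccc(OCc3ccccc3)c(OCc3ccccc3)c1)[C@@H](OCc1ccccc1)C2 | intermediate
18 | (2S,3S,4R)-3,5,7-tris(benzyloxy)-2-[3,4-bis(benzyloxy)phenyl]chroman-4-ol (2,3-cis-3,4-trans) | C(c3ccccc3)Oc1cc(OCc3ccccc3)c2c(c1)O[C@@H](c1ccc(OCc3ccccc3)c(OCc3ccccc3)c1)[C@@H](OCc1ccccc1)[C@@H]2O | intermediate
19 | (2S,3R)-3,5,7-tris(benzyloxy)-2-[3,4-bis(benzyloxy)phenyl]chroman-4-one (2,3-cis) | C(c3ccccc3)Oc1cc(OCc3ccccc3)c2c(c1)O[C@@H](c1ccc(OCc3ccccc3)c(OCc3ccccc3)c1)[C@@H](OCc1ccccc1)C2=O | intermediate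
20 | (2S,3S,4S)-3,5,7-tris(benzyloxy)-2-[3,4-bis(benzyloxy)phenyl]chroman-4-ol (all-cis) | C(c3ccccc3)Oc1cc(OCc3ccccc3)c2c(c1)O[C@@H](c1ccc(OCc3ccccc3)c(OCc3ccccc3)c1)[C@@H](OCc1ccccc1)[C@H]2O | intermediate
21 | [8-bromo-3,5,7,3',4'-penta-O-benzyl-epicatechin]-(4β→8)-[5,7,3',4'-tetra-O-benzyl-epicatechin]-(4β→O→4)-[(2S,3S,4S)-3,5,7,3',4'-penta-O-benzyl-flavan-3,4-diol] | C(c3ccccc3)Oc1cc(OCc3ccccc3)c2c(c1Br)O[C@H](c1ccc(OCc3ccccc3)c(OCc3ccccc3)c1)[C@H](OCc1ccccc1)[C@H]2c1c(OCc3ccccc3)cc(OCc3ccccc3)c2c1O[C@H](c1ccc(OCc3ccccc3)c(OCc3ccccc3)c1)[C@H](O)[C@H]2O[C@H]1c2c(OCc3ccccc3)cc(OCc3ccccc3)cc2O[C@@H](c2ccc(OCc3ccccc3)c(OCc3ccccc3)c2)[C@H]1OCc1ccccc1 | intermediate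
22 | CNP0310719.1, epicatechin-(4β→8)-epicatechin-(4β→O→4)-[(2S,3S,4S)-2-(3,4-dihydroxyphenyl)chromane-3,4,5,7-tetrol] | Oc1cc(O)c2c(c1)O[C@H](c1ccc(O)c(O)c1)[C@H](O)[C@H]2c1c(O)cc(O)c2c1O[C@H](c1ccc(O)c(O)c1)[C@H](O)[C@H]2O[C@H]1c2c(O)cc(O)cc2O[C@@H](c2ccc(O)c(O)c2)[C@H]1O | target

**Totals**

Total step count: 17.
Longest linear sequence: 9 steps (1 → 2 → 5 → 7 → 8 → 9 → 10 → 15 → 21 → 22; steps 1, 3, 4, 5, 6, 7, 11, 16, 17).

**Steps most likely to fail**

Step 4. After the iodane has added, the C3 cation may lose H-2 and aromatise to a 3-substituted benzofuran, or the acid set free may isomerise the exocyclic alkene before it is oxidised. The fallback sets out from 5 and comes back at 7, and still forms the pyran ring by one-carbon ring expansion. Dihydroxylation of the exocyclic alkene (catalytic OsO4, N-methylmorpholine N-oxide, acetone–H2O) should give racemic 4,6-bis(benzyloxy)-2-[3,4-bis(benzyloxy)phenyl]-3-(hydroxymethyl)-2,3-dihydro-1-benzofuran-3-ol F1. Selective sulfonylation of the primary hydroxyl (TsCl, pyridine, 0 °C) should give the primary 4-methylbenzenesulfonate F2. Warming F2 with LiClO4 and CaCO3 in THF should trigger the classical semipinacol shift of the ring-A carbon onto the CH2OTs carbon under non-acidic conditions, giving 7.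

Step 16. The C4 cation may be attacked by the free ring-A carbons of 20 (C–C instead of C–O bond), or by the 3-OH of a second molecule of 15, or the product ether may re-ionise. The fallback sets out from 8 and 14 and comes back at 21. BF3·OEt2 coupling of 14 with 8 (two-fold excess, CH2Cl2, −78 °C) should give the sulfur-free dimer [8-bromo-3,5,7,3',4'-penta-O-benzyl-epicatechin]-(4β→8)-[5,7,3',4'-tetra-O-benzyl-epicatechin] F6. DDQ oxidation of F6 in CH2Cl2 in the presence of 20 (3 equiv) should then form the C4 cation of the lower unit directly from C–H, and 20 should trap it on the β face. This is the benzylic oxidation of steps 6, 10 and 13 with 20 as the alcohol; any 19 formed from 20 by over-oxidation is returned through step 15.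

Step 5. Equilibration at C2 may be slower than reduction, or the facial and cis selectivity of the catalyst may be low, giving stereoisomer mixtures. The fallback sets out from 7 and comes back at 8. Reduction with LiBH(s-Bu)3 (L-Selectride) in THF at −78 °C, which gives the 2,3-cis alcohol from this ketone, should give 8 as the racemate, that is together with its antipode (2S,3S)-5,7-bis(benzyloxy)-2-[3,4-bis(benzyloxy)phenyl]chroman-3-ol F3. Esterification of the mixture with (S)-2-methoxy-2-phenylacetic acid (DCC, DMAP, CH2Cl2) should give the diastereomeric esters, the (S)-2-methoxy-2-phenylacetate of 8 F4 and the (S)-2-methoxy-2-phenylacetate of the antipode F5, which are separated by chromatography. Methanolysis of F4 (K2CO3, MeOH–THF) returns 8.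

Further compounds
F1 | step 4 | racemic 4,6-bis(benzyloxy)-2-[3,4-bis(benzyloxy)phenyl]-3-(hydroxymethyl)-2,3-dihydro-1-benzofuran-3-ol | OCC1(O)c2c(OCc3ccccc3)cc(OCc3ccccc3)cc2OC1c1ccc(OCc3ccccc3)c(OCc3ccccc3)c1
F2 | step 4 | primary 4-methylbenzenesulfonate of F1 | Cc1ccc(cc1)S(=O)(=O)OCC1(O)c2c(OCc3ccccc3)cc(OCc3ccccc3)cc2OC1c1ccc(OCc3ccccc3)c(OCc3ccccc3)c1
F3 | step 5 | (2S,3S)-5,7-bis(benzyloxy)-2-[3,4-bis(benzyloxy)phenyl]chroman-3-ol | C(c3ccccc3)Oc1cc(OCc3ccccc3)c2c(c1)O[C@@H](c1ccc(OCc3ccccc3)c(OCc3ccccc3)c1)[C@@H](O)C2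
F4 | step 5 | (S)-2-methoxy-2-phenylacetate of 8 | C(c3ccccc3)Oc1cc(OCc3ccccc3)c2c(c1)O[C@H](c1ccc(OCc3ccccc3)c(OCc3ccccc3)c1)[C@H](OC(=O)[C@@H](OC)c1ccccc1)C2
F5 | step 5 | (S)-2-methoxy-2-phenylacetate of F3 | C(c3ccccc3)Oc1cc(OCc3ccccc3)c2c(c1)O[C@@H](c1ccc(OCc3ccccc3)c(OCc3ccccc3)c1)[C@@H](OC(=O)[C@@H](OC)c1ccccc1)C2
F6 | step 16 | [8-bromo-3,5,7,3',4'-penta-O-benzyl-epicatechin]-(4β→8)-[5,7,3',4'-tetra-O-benzyl-epicatechin] | C(c3ccccc3)Oc1cc(OCc3ccccc3)c2c(c1Br)O[C@H](c1ccc(OCc3ccccc3)c(OCc3ccccc3)c1)[C@H](OCc1ccccc1)[C@H]2c1c(OCc3ccccc3)cc(OCc3ccccc3)c2c1O[C@H](c1ccc(OCc3ccccc3)c(OCc3ccccc3)c1)[C@H](O)C2
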